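The vessel is closed and stirred, so what leaves the starting material stays in the count, and in the alpha run at 90.0 s the loss of 22.3% is more than the 7.5% of target.

| setting | alpha | eta | north | north-east | east | south-east | north-west |
|---|---|---|---|---|---|---|---|
| starting material | 0.010 M | 0.010 M | 0.010 M | 0.010 M | 0.010 M | 0.010 M | 0.010 M |
| second substrate | 10 mM | 10 mM | 10.0 mM | 10.0 mM | 10.0 mM | 10.0 mM | 10.0 mM |
| protic impurity | 0.13 mM | 0.10 mM | 0.200 mM | 0.200 mM | 0.200 mM | 0.200 mM | 0.200 mM |
| enzyme | 1 µM | 1 µM | 1.0 µM | 0.60 µM | 4.0 µM | 0.30 µM | 3.0 µM |
| remark | run made earlier | run made earlier |  |  |  |  |  |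
| time |  |  | 2.5 min | 2.5 min | 2.5 min | 2.5 min | 2.5 min |

- alpha (time / s: target / %, starting material / %): 10.0: 0.8, 96.7; 12.0: 0.8, 95.9; 15.0: 1.5, 95.0; 25.0: 2.0, 92.4; 40.0: 3.1, 88.3; 60.0: 4.7, 84.0; 90.0: 7.5, 77.7
- eta (time / s: target / %, starting material / %): 10.0: 0.6, 96.7; 15.0: 1.5, 95.0; 25.0: 2.3, 92.9; 40.0: 3.2, 89.0; 50.0: 4.6, 87.1; 80.0: 6.9, 80.4; 90.0: 7.2, 78.3

(each reading ± 0.3 percentage points)

1. the flasks by amount of target, in percent of the starting material charged, highest first, at 2.5 min (north / north-east / east / south-east / north-west)
2. the amount of target, in percent of the starting material charged of the flask you put first, at 2.5 min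
3. the amount of target, in percent of the starting material charged of the flask you put last, at 2.5 min

- the earlier runs were read with a standard deviation of 0.3 percentage points
- no earlier run changes the charge of enzyme; that part of a forecast is a guess

I pool both runs from 25.0 s to 90.0 s, leaving out the first seconds, and treat the loss as pseudo-first-order:

loss constant = 0.159 min⁻¹; target share of the loss = 35.5%

Could the missing material be waiting on the enzyme and turn into target later? In the alpha run 14.8% is missing, and the enzyme charge, if each enzyme holds one starting material, can hold 0.0100%, far less. So I guess that the rest leaves by an enzyme-free way, at 0.102 min⁻¹. No earlier run changes the enzyme charge, so this stays a guess.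

Then one quantity joins the two ends: the crossover charge, the enzyme charge at which the enzyme way and the enzyme-free way draw equally, 1.82 µM. At the short end, with little starting material used, target at a fixed time grows in this picture in proportion to c(enzyme). At the long end, with the starting material used up, target in this picture tends to the share c(enzyme)/(c(enzyme) + crossover).

But the protic impurity is new at 0.200 mM. Target at 90.0 s reads 7.5% and 7.2% for the two earlier charges, with a scatter of 0.3 percentage points, which shows little. If each impurity takes one starting material, it costs 2.00%, so I scale by that:

target = (1 − c(impurity)/c(starting material)) × share × (1 − exp(−k × (1 + c(enzyme)/crossover) × t)), with k the enzyme-free constant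

East: 37.7%. South-east: 3.58%. Both factors rise with the enzyme charge, so my order follows the charges. East is the figure I trust least, its charge lying 4.00 times above the measured one, further than south-east's lies below it.

The forecast says east > north-west > north > north-east > south-east, with 38% and 3.6%, on the ground “Assuming rate scales with enzyme”.

The flasks give east > north-west > north > north-east > south-east, with 40.1% and 3.59%.

    starting material + enzyme ⇌ complex A (K = 40.0 L mol⁻¹, k = 67000 L mol⁻¹ s⁻¹)
    complex A → enzyme + target (k = 2600 min⁻¹)
    second substrate + enzyme ⇌ complex B (K = 48.0 L mol⁻¹, k = 88000 L mol⁻¹ s⁻¹)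
    complex B → enzyme + second product (k = 1300 min⁻¹)
    starting material + protic impurity → quenched substrate (k = 2200 L mol⁻¹ min⁻¹)
    starting material → uncatalysed product (k = 0.100 min⁻¹)

By 2.50 min in east, the protic impurity stands at 0% and quenched substrate at 2.00%, while the enzyme has made 40.1% of target beside 16.6% of uncatalysed product. In south-east, whose charge lies under the crossover, uncatalysed product at 21.3% stands above target at 3.59%. My east figure lies 2.4 points under the flask.

Now take south-east read at 10 min. The same crossover gives 9.68% of target, and the flask gives 10.3%, beside 57.6% of uncatalysed product.

The readings stem from a simulated flask with constants of no real substance; the scatter is artificial.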